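The runs are simulated for substances that don't exist; noise was put on by code.

**The task.** The chemist on Friday's flask must say how much product stands there at 3.0 h, and whether any remedy pays.

| flask | substrate | solid reagent | initiator | temperature | remark | time |
|---|---|---|---|---|---|---|
| Friday's | 0.050 M | 0.80 equiv | 3.4 mol% | 25 °C | the very flask that is asked about, followed so far |  |
| Thursday's | 0.025 M | 0.80 equiv | 3.4 mol% | 20 °C | run made earlier |  |
| flask | 0.050 M | 0.800 equiv | 3.4 mol% | 25 °C |  | 3.0 h |

| run | time / min | product / % | substrate / % |
|---|---|---|---|
| Friday's | 50.0 | 78.9 | 20.1 |
| Friday's | 90.0 | 79.7 | 19.7 |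
| Friday's | 150 | 79.4 | 19.4 |
| Friday's | 180 | 79.6 | 18.8 |
| Thursday's | 1.33 | 65.5 | 34.4 |
| Thursday's | 4.00 | 79.1 | 20.6 |
| Thursday's | 6.00 | 79.9 | 20.4 |
| Thursday's | 10.0 | 79.5 | 20.2 |

(each reading ± 0.5 percentage points)

- epsilon: change nothing and wait 50 min more
- beta: at 3.0 h raise the temperature by 25 K, then wait 50 min
- alpha: at 3.0 h add substrate, 50.0% of the amount charged, then wait 50 min
- eta: at 3.0 h take out 90% of the product then present, then wait 50 min

- given per volume of solution although it is solid: solid reagent
- product taken out counts as made
- what was read earlier has a scatter of 0.5 percentage points, one standard deviation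
- at the start none of the solid reagent is in solution
- additions bring no volume worth counting

- product, in percent of the substrate first charged, at 3.0 h
- the remedy with the largest gain of product, or "none" below 2 percentage points (epsilon / beta / alpha / eta / none)
- product present, with what was taken out counted in, in percent of the substrate first charged, after beta
- product present, with what was taken out counted in, in percent of the substrate first charged, after alpha

**Starting slope.** You can solve the curve at both ends and join them. Friday's first reading, at 50.0 min, already stands at 78.9%, so the rise must be read from Thursday's run. Its first reading gives a chord of 0.492 /min in fractions of the charge, with the scatter of that reading.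

**Upper level.** Take the solid reagent as the limiting reagent, one unit used per unit of product. The reagent ceiling, the fraction of the substrate that its charge can turn into product, is then 80.0%. Friday's readings average 79.4%, just under it.

**The knee.** Thursday's chord meets the ceiling at 1.62 min, and its reading at 4.00 min already stands at 79.1%. Friday's flask is on the level by 50.0 min. Its substrate still drifts from 20.1% to 18.8%, while its product stays flat.

**My reckoning.** For Friday's flask I commit to 79.4% now. The headroom under the ceiling is 0.6 percentage points, less than the 2 points a remedy must gain. No remedy adds solid reagent, so the ceiling stands for each. I therefore expect 79.4% after beta and after alpha, and choose none.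

**The forecast.** It gives 79.6% now, 79.7% after beta and 79.7% after alpha, where I gave 79.4% for each. It also chooses none, on the ground that “the reagent has simply run out”.

**The result.** Friday's flask gives 79.4% now, 79.4% after beta and 79.4% after alpha, and the best remedy is none.

    initiator → 2 initiating radical (k = 3.08 × 10⁻⁵ /s, Ea = 98.0 kJ/mol)
    substrate + initiating radical → capped initiator + first chain carrier (k = 8.27 × 10⁶ /M/s, Ea = 11.0 kJ/mol)
    partner + first chain carrier → product + second chain carrier (k = 4.10 × 10⁵ /M/s, Ea = 8.00 kJ/mol)
    substrate + second chain carrier → released group + first chain carrier (k = 1.28 × 10⁶ /M/s, Ea = 17.0 kJ/mol)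
    2 first chain carrier → ended chains A (k = 2.00 × 10⁶ /M/s, Ea = 16.0 kJ/mol)
    2 second chain carrier → ended chains B (k = 5.00 × 10⁷ /M/s, Ea = 8.00 kJ/mol)
    partner → decomposed reagent (k = 4.12 × 10⁻⁴ /s, Ea = 98.0 kJ/mol)
    solid reagent ⇌ partner, rate k8*(cs8 - [partner]) while solid is left; crystals form when [partner] > cs8 (solubility = 21.0 mM, k = 0.153 /s)
    (constants at 25 °C)

**Second flask.** At 180 min Friday's flask holds solid reagent 0%, and its product stands 0.60 points under the ceiling of 80.0%. The decomposed reagent there equals 0.592% of the substrate charged. Now charge a neighbour with 0.320 equiv of solid reagent, all else held. Its ceiling is 32.0%. At 180 min it holds solid reagent 0%, product 31.8% and substrate 66%.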